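I reckoned this flask by counting turnovers.

substrate 0.33 M; precatalyst 0.33 mM

- the form that holds most of the catalyst when 50% of the substrate are converted (catalyst intermediate A / free catalyst / precatalyst / catalyst intermediate B)
- its share of the catalyst then

    catalyst intermediate B → free catalyst + target (k1 = 26.5 min⁻¹)
    substrate + free catalyst → catalyst intermediate A (k2 = 2.16 M⁻¹ min⁻¹)
    precatalyst ⇌ free catalyst (K3 = 0.12, k3 = 5.41 × 10⁻⁴ min⁻¹)
    catalyst intermediate A → catalyst intermediate B (k4 = 3.22 min⁻¹)

In this flask the catalyst goes round: free catalyst takes up substrate to give catalyst intermediate A, which becomes catalyst intermediate B, which releases target and free catalyst. Precatalyst stands outside the round (off-cycle) and exchanges with free catalyst. At 50% conversion [substrate] is 0.165 M. It exceeds the catalyst by so much that free catalyst is consumed in a pseudo-first-order way, and it waits 2.81 min per turnover. Catalyst intermediate A waits 0.311 min and catalyst intermediate B 0.0377 min. Each form of the round passes the same flow, so its amount goes with its wait. Precatalyst, held to free catalyst by the equilibrium constant 0.12, adds a wait of 23.4 min. The sum, 26.5 min, is the turn time: the minutes a charged catalyst needs per turnover, dormant spells counted. Each form's share of the catalyst is its wait over that sum.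

I took the exchange as equilibrated because, even at the shorter turn time of the full charge, the 500 turnovers to that conversion take 4.67 d, much longer than the exchange's relaxation half-life of 0.0953 d. So I committed to precatalyst at 88.1%.

The forecast named precatalyst at 88%, “leaving most of the catalyst dormant”, the same form and about the same share as mine.

The simulation gave precatalyst at 88.1%, reached at 6.58 d, with free catalyst at 10.6%.

The turn time carries on to later in this flask. At a conversion of 0.7 [substrate] is 0.0990 M, which stretches the turn time to 44.0 min. The rate goes as the inverse of the turn time, so I reckoned it at 0.602 of its value at 50% conversion. In this flask, at 11.3 d, that ratio of rates stood at 0.60.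

The numbers are invented; what happens was integrated by code.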